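**Plan**

Numbering: ring A = C1 (C=O), C2 (C–CH3), C3 (=CH), C4 (CH–O-acyl), C5 (fusion CH), C6 (fusion C–CH3), C7 (CH2). Ring B = C5, C6, C8, C9, C10 (OH, iPr).
Enabling feature: six ring A atoms (C6, C7, C1, C2, C3, C4) carry O on C1 and CH3 on C2 in the pattern of 2-methylanisole. The seventh atom, C5, lies between C4 and C6 and is also the ring B neighbour of C10. Ring A is therefore a 3-methoxy-4-methylphenyl ring plus one acylcarbene carbon held on a C8–C9–C10 tether.
Retrosynthetic cuts, in order: acyl–O at C4; the C4–O bond (back to CH2 through the C4 ketone); C6–CH3; C10–iPr; C5–C4 together with C5–C6 (Buchner); C5–C10 (diazoketone); C8–C9 (Knoevenagel).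
Forward: the three-carbon chain is grown on the arene, then rings B and A arise in one step (ring B by closure onto C6, ring A by expansion of the benzene ring). The iPr group, the angular CH3, the C4 oxygen and the coumaroyl group follow in that order.
Stereochemistry: C5 comes from the chiral dirhodium catalyst. C10 comes from addition to the ketone face next to C5–H. C6 comes from a silicon tether on the C10 oxygen, which forces CH3 cis to OH and makes the ring fusion trans. C4 comes from hydride delivery directed by the C10–OH.

Key step: step 4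

Assumption: Rh2(S-PTTL)4 is taken to give the (8aR) enantiomer of 9. If the sense of induction is the opposite, Rh2(R-PTTL)4 from D-tert-leucine is used and nothing else changes.
Note on names: systematic names use azulene locants (1 = C10, 2 = C9, 3 = C8, 3a = C6, 4 = C7, 5 = C1, 6 = C2, 7 = C3, 8 = C4, 8a = C5). The Why lines use C1–C10.

**Route**

Step 1
Reactants: 1 3-methoxy-4-methylbenzaldehyde; 2 malonic acid
Product: 3 (E)-3-(3-methoxy-4-methylphenyl)prop-2-enoic acid
Conditions: pyridine, piperidine (cat.), 100 °C
Reagents that add atoms: malonic acid (2), OC(=O)CC(O)=O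
Why: Knoevenagel–Doebner condensation with decarboxylation in the same flask, which routinely turns electron-rich benzaldehydes into the E-cinnamic acids and here forms C8–C9.

Step 2
Reactants: 3 (E)-3-(3-methoxy-4-methylphenyl)prop-2-enoic acid
Product: 4 3-(3-methoxy-4-methylphenyl)propanoic acid
Conditions: H2 (1 atm), 10% Pd/C, EtOAc, rt
Reagents that add atoms: none
Why: Heterogeneous catalytic hydrogenation saturates the conjugated alkene and leaves the arene, the ether and the acid untouched.

Step 3
Reactants: 4 3-(3-methoxy-4-methylphenyl)propanoic acid; 5 (trimethylsilyl)diazomethane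
Product: 7 1-diazo-4-(3-methoxy-4-methylphenyl)butan-2-one, via acid chloride 6 (not isolated)
Conditions: (COCl)2, DMF (cat.), CH2Cl2, 0 °C to rt, evaporate; then TMSCHN2 (2 equiv), THF/MeCN, 0 °C
Reagents that add atoms: (trimethylsilyl)diazomethane (5), C[Si](C)(C)C=[N+]=[N-]; oxalyl chloride, ClC(=O)C(=O)Cl (chlorine of 6 only)
Why: Acylation of a diazoalkane by an acid chloride (the first half of the Arndt–Eistert sequence) forms C5–C10, and chloride removes the silyl group so that the terminal diazoketone results.

Step 4
Reactants: 7 1-diazo-4-(3-methoxy-4-methylphenyl)butan-2-one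
Product: 9 (8aR)-5-methoxy-6-methyl-3,8a-dihydroazulen-1(2H)-one, via norcaradiene 8 (not isolated)
Conditions: Rh2(S-PTTL)4, dirhodium tetrakis[N-phthaloyl-(S)-tert-leucinate] (1 mol %), CH2Cl2, 0 °C, 7 added over 2 h; evaporated cold, crude 9 used at once
Reagents that add atoms: none
Why: Rhodium-bound loss of N2 from 7 gives an electrophilic acylcarbene whose carbon, C5, cyclopropanates the ipso–ortho bond C6–C4 of the arene to norcaradiene 8, and disrotatory six-electron electrocyclic opening of the C4–C6 bond of 8 leaves C5 inserted between C4 and C6 in cycloheptatriene 9. The closest known chemistry is this very reaction type, the intramolecular Buchner reaction of 1-diazo-4-arylbutan-2-ones to dihydroazulenones, including enantioselective versions with chiral dirhodium carboxylates. Ring B closes as a five-membered ring when C5 bonds to C6 at the end of the three-atom tether C10–C9–C8 (intramolecular cyclopropanation), whereas ring A is not closed end to end but arises by one-carbon expansion of the benzene ring in the electrocyclic step. C5 is the only stereocentre that survives in 9 and is set by the catalyst, whose phthalimido walls decide which face of the arene meets the carbene; the C4 and C6 centres of 8 follow from C5 because the short tether allows only a cis-fused cyclopropane, and they vanish on opening. The step needs the C6–C4 bond to react and not C6–C7, which the substrate secures twice over, since C7 is flanked by the side chain and the methoxy group while C4 is an unhindered CH para to the methoxy donor and so the most nucleophilic ortho carbon. It also needs the concerted opening to win over heterolysis of 8 to a 2-tetralone, which the electron-poor carboxylate ligands and strictly acid-free handling favour.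

Step 5
Reactants: 9 (8aR)-5-methoxy-6-methyl-3,8a-dihydroazulen-1(2H)-one; 10 isopropylmagnesium chloride
Product: 12 (1R,8aR)-1-hydroxy-6-methyl-1-(propan-2-yl)-2,3,8,8a-tetrahydroazulen-5(1H)-one, via methoxytriene carbinol 11 (not isolated)
Conditions: CeCl3 (anhydrous, 2 equiv), iPrMgCl (2 equiv), THF, −78 °C; then 1 M aq HCl, 0 °C to rt
Reagents that add atoms: isopropylmagnesium chloride (10), CC(C)[Mg]Cl; water, O
Why: CeCl3-mediated Grignard 1,2-addition (organocerium addition) is nucleophilic but almost non-basic and so outruns enolisation at the labile C5–H, the reagent enters the cyclopentanone on the face of the small C5–H and away from the C4=C3 arm of the folded ring A, which sets C10 with iPr cis to C5–H and OH on the other face, and the acidic quench then hydrolyses the dienol ether (protonation at C4, or at C2 followed by acid-catalysed conjugation) to the cross-conjugated dienone without touching C5.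

Step 6
Reactants: 12 (1R,8aR)-1-hydroxy-6-methyl-1-(propan-2-yl)-2,3,8,8a-tetrahydroazulen-5(1H)-one; 13 (bromomethyl)chlorodimethylsilane
Product: 14 (1R,8aR)-1-{[(bromomethyl)dimethylsilyl]oxy}-6-methyl-1-(propan-2-yl)-2,3,8,8a-tetrahydroazulen-5(1H)-one
Conditions: BrCH2SiMe2Cl, Et3N, DMAP (cat.), CH2Cl2, 0 °C to rt
Reagents that add atoms: (bromomethyl)chlorodimethylsilane (13), C[Si](C)(Cl)CBr
Why: Silyl ether formation under nucleophilic catalysis with a chlorosilane about the size of Me3SiCl, which tertiary alcohols accept, places the one-carbon radical precursor on the C10 oxygen.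

Step 7
Reactants: 14 (1R,8aR)-1-{[(bromomethyl)dimethylsilyl]oxy}-6-methyl-1-(propan-2-yl)-2,3,8,8a-tetrahydroazulen-5(1H)-one
Product: 15 siloxane-bridged enone (ring A: C1=O, C2(CH3)=C3, C4H2, C7H2; trans-fused to ring B; bridge C10–O–SiMe2–CH2–C6 on the face opposite to C5–H; iPr on C10)
Conditions: Bu3SnH (1.3 equiv, syringe pump), AIBN (cat.), PhH (0.01 M), 80 °C
Reagents that add atoms: none
Why: Silicon-tethered radical cyclisation (Nishiyama–Stork type) in which the nucleophilic silylmethyl radical adds 6-exo to C6, the β-carbon of the C6=C7–C1=O enone, to give the stabilised C7 α-keto radical that takes hydrogen from the stannane; the O–Si–CH2 bridge spans the 1,3-positions C10 and C6 of ring B and can close only on the face of the C10 oxygen, so the new C6–CH2 bond is cis to O and trans to C5–H, and the other acceptor carbon C3 is out of reach of the tether.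

Step 8
Reactants: 15 siloxane-bridged enone
Product: 16 (1R,3aR,8aR)-1-hydroxy-3a,6-dimethyl-1-(propan-2-yl)-2,3,3a,4,8,8a-hexahydroazulen-5(1H)-one
Conditions: TBAF·3H2O (5 equiv), DMF, 70 °C
Reagents that add atoms: none
Why: Fluoride-promoted protodesilylation of a hydroxyl-tethered alkylsilane, the second half of the radical reductive-methylation tactic, in which fluoride and the nearby C10 alkoxide make silicon pentacoordinate, the CH2–Si bond breaks with protonation by water, and the CH2 group becomes the angular methyl with C6 unchanged.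

Step 9
Reactants: 16 (1R,3aR,8aR)-1-hydroxy-3a,6-dimethyl-1-(propan-2-yl)-2,3,3a,4,8,8a-hexahydroazulen-5(1H)-one
Product: 17 (1R,3aR,8aR)-1-hydroxy-3a,6-dimethyl-1-(propan-2-yl)-2,3,3a,8a-tetrahydroazulene-5,8(1H,4H)-dione
Conditions: Rh2(cap)4, dirhodium tetrakis(caprolactamate) (1 mol %), 70% aq TBHP (10 equiv), ClCH2CH2Cl, 40 °C
Reagents that add atoms: tert-butyl hydroperoxide, CC(C)(C)OO
Why: Dirhodium caprolactamate/TBHP allylic oxidation, a known way from α,β-enones to 1,4-ene-diones, in which the tert-butylperoxy radical abstracts the γ-hydrogen at C4, the C–H whose radical is delocalised over C4–C3–C2 next to the carbonyl, while the near-neutral medium spares the C10 alcohol and the C5–H that becomes α to the new ketone.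

Step 10
Reactants: 17 (1R,3aR,8aR)-1-hydroxy-3a,6-dimethyl-1-(propan-2-yl)-2,3,3a,8a-tetrahydroazulene-5,8(1H,4H)-dione
Product: 18 (1R,3aR,8S,8aS)-1,8-dihydroxy-3a,6-dimethyl-1-(propan-2-yl)-2,3,3a,4,8,8a-hexahydroazulen-5(1H)-one
Conditions: Me4NBH(OAc)3 (5 equiv), MeCN/AcOH 1:1, −20 °C
Reagents that add atoms: none
Why: Evans–Saksena hydroxyl-directed reduction, in which the C10–OH exchanges onto boron and delivers hydride through a six-membered transition state to the face of the C4 carbonyl on which that oxygen lies (the face of the angular methyl), so that the new C4–OH appears on the opposite face, cis to C5–H as in the target, while the C1 carbonyl has no hydroxyl within reach and is not reduced by this mild reagent.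

Step 11
Reactants: 19 p-coumaric acid
Product: 21 (E)-3-{4-[(tert-butyldimethylsilyl)oxy]phenyl}prop-2-enoic acid, via bis-silyl derivative 20 (not isolated)
Conditions: TBSCl (2.5 equiv), imidazole, DMF, rt; then AcOH/THF/H2O, rt
Reagents that add atoms: tert-butyldimethylsilyl chloride, CC(C)(C)[Si](C)(C)Cl
Why: Exhaustive silylation followed by selective hydrolysis of the far more labile silyl ester leaves only the phenol masked and the E-alkene untouched.

Step 12
Reactants: 18 (1R,3aR,8S,8aS)-1,8-dihydroxy-3a,6-dimethyl-1-(propan-2-yl)-2,3,3a,4,8,8a-hexahydroazulen-5(1H)-one; 21 (E)-3-{4-[(tert-butyldimethylsilyl)oxy]phenyl}prop-2-enoic acid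
Product: 22 C4 (azulene C8) ester of diol 18 with acid 21, C10–OH free, configuration of 18 retained
Conditions: DCC, DMAP (0.3 equiv), CH2Cl2, rt
Reagents that add atoms: acid 21, OC(=O)/C=C/c1ccc(O[Si](C)(C)C(C)(C)C)cc1
Why: Steglich esterification acylates only the secondary allylic C4–OH because the hindered tertiary C10–OH is inert, and since the C4–O bond is never broken the configuration at C4 is kept.

Step 13
Reactants: 22 silyl-protected coumarate
Product: 23 target, (3R,3aS,4S,8aR)-3-hydroxy-6,8a-dimethyl-7-oxo-3-(propan-2-yl)-1,2,3,3a,4,7,8,8a-octahydroazulen-4-yl (E)-3-(4-hydroxyphenyl)prop-2-enoate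
Conditions: TBAF, AcOH (1:1), THF, 0 °C
Reagents that add atoms: none
Why: Buffered fluoride cleavage of an aryl silyl ether is fast at 0 °C and mild enough for the cinnamate ester, the γ-acyloxy enone and the tertiary alcohol.

**Compound list**

1 | 3-methoxy-4-methylbenzaldehyde | COc1cc(C=O)ccc1C | starting material
2 | malonic acid | OC(=O)CC(O)=O | starting material
3 | (E)-3-(3-methoxy-4-methylphenyl)prop-2-enoic acid | COc1cc(/C=C/C(O)=O)ccc1C | intermediate
4 | 3-(3-methoxy-4-methylphenyl)propanoic acid | COc1cc(CCC(O)=O)ccc1C | intermediate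
5 | (trimethylsilyl)diazomethane | C[Si](C)(C)C=[N+]=[N-] | starting material
6 | 3-(3-methoxy-4-methylphenyl)propanoyl chloride | COc1cc(CCC(Cl)=O)ccc1C | intermediate
7 | 1-diazo-4-(3-methoxy-4-methylphenyl)butan-2-one | COc1cc(CCC(=O)C=[N+]=[N-])ccc1C | intermediate
8 | norcaradiene (cyclopropane C4–C5–C6, diene C7=C1(OMe)–C2(Me)=C3, C10 ketone, C5–H endo to the six-membered ring) | COC1=C[C@@]23CCC(=O)[C@@H]2[C@H]3C=C1C | intermediate
9 | (8aR)-5-methoxy-6-methyl-3,8a-dihydroazulen-1(2H)-one | COC1=C(C)C=C[C@H]2C(=O)CCC2=C1 | intermediate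
10 | isopropylmagnesium chloride | CC(C)[Mg]Cl | starting material
11 | (1R,8aR)-5-methoxy-6-methyl-1-(propan-2-yl)-1,2,3,8a-tetrahydroazulen-1-ol | COC1=C(C)C=C[C@@H]2C(=C1)CC[C@@]2(O)C(C)C | intermediate
12 | (1R,8aR)-1-hydroxy-6-methyl-1-(propan-2-yl)-2,3,8,8a-tetrahydroazulen-5(1H)-one | CC1=CC[C@@H]2C(=CC1=O)CC[C@@]2(O)C(C)C | intermediate
13 | (bromomethyl)chlorodimethylsilane | C[Si](C)(Cl)CBr | starting material
14 | (1R,8aR)-1-{[(bromomethyl)dimethylsilyl]oxy}-6-methyl-1-(propan-2-yl)-2,3,8,8a-tetrahydroazulen-5(1H)-one | CC1=CC[C@@H]2C(=CC1=O)CC[C@@]2(O[Si](C)(C)CBr)C(C)C | intermediate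
15 | siloxane-bridged enone (C10–O–SiMe2–CH2–C6 bridge cis on ring B, C5–H on the opposite face) | CC1=CC[C@@H]2[C@@]3(C[Si](C)(C)O[C@@]2(C(C)C)CC3)CC1=O | intermediate
16 | (1R,3aR,8aR)-1-hydroxy-3a,6-dimethyl-1-(propan-2-yl)-2,3,3a,4,8,8a-hexahydroazulen-5(1H)-one | CC1=CC[C@@H]2[C@](C)(CC[C@@]2(O)C(C)C)CC1=O | intermediate
17 | (1R,3aR,8aR)-1-hydroxy-3a,6-dimethyl-1-(propan-2-yl)-2,3,3a,8a-tetrahydroazulene-5,8(1H,4H)-dione | CC1=CC(=O)[C@@H]2[C@](C)(CC[C@@]2(O)C(C)C)CC1=O | intermediate
18 | (1R,3aR,8S,8aS)-1,8-dihydroxy-3a,6-dimethyl-1-(propan-2-yl)-2,3,3a,4,8,8a-hexahydroazulen-5(1H)-one | CC1=C[C@H](O)[C@@H]2[C@](C)(CC[C@@]2(O)C(C)C)CC1=O | intermediate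
19 | p-coumaric acid | OC(=O)/C=C/c1ccc(O)cc1 | starting material
20 | tert-butyldimethylsilyl (E)-3-{4-[(tert-butyldimethylsilyl)oxy]phenyl}prop-2-enoate | CC(C)(C)[Si](C)(C)OC(=O)/C=C/c1ccc(O[Si](C)(C)C(C)(C)C)cc1 | intermediate
21 | (E)-3-{4-[(tert-butyldimethylsilyl)oxy]phenyl}prop-2-enoic acid | OC(=O)/C=C/c1ccc(O[Si](C)(C)C(C)(C)C)cc1 | intermediate
22 | C4 ester of 18 with 21 (silyl-protected coumarate) | CC1=C[C@H](OC(=O)/C=C/c2ccc(O[Si](C)(C)C(C)(C)C)cc2)[C@@H]2[C@](C)(CC[C@@]2(O)C(C)C)CC1=O | intermediate
23 | (3R,3aS,4S,8aR)-3-hydroxy-6,8a-dimethyl-7-oxo-3-(propan-2-yl)-1,2,3,3a,4,7,8,8a-octahydroazulen-4-yl (E)-3-(4-hydroxyphenyl)prop-2-enoate | CC1=C[C@H](OC(=O)/C=C/c2ccc(O)cc2)[C@@H]2[C@](C)(CC[C@@]2(O)C(C)C)CC1=O | target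

**Step count**

Total step count: 13.
Longest linear sequence: 12 steps (steps 1–10, 12 and 13, from aldehyde 1). Step 11 is a one-step side branch.

**Steps most likely to fail**

The key step is rated below the three steps listed here. Its regiochemistry and its enantioselective form both rest on close analogues. Its main weakness, the lability of C5–H in 9, is carried by step 5.

1. Step 7.
- What may go wrong: hydrogen transfer from the stannane, or an internal hydrogen shift, may quench the silylmethyl radical before it attacks the fully substituted C6.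
- Fallback (polar, alkoxide-guided methylation in place of the radical tether): it sets out from 11, which is isolated for this purpose by quenching step 5 with pH 7 buffer instead of acid.
- Brief hydrolysis with oxalic acid in aqueous THF at 0 °C protonates the dienol ether kinetically at C2. This should give the non-conjugated ketone with the C6=C7–C1=O enone and an isolated C3=C4 alkene F1, in which C6 is the only acceptor carbon.
- Excess MeMgBr with catalytic CuI in THF at −40 °C first converts C10–OH into its magnesium alkoxide and then adds methyl to C6. The metal held on the alkoxide and the isopropyl group, which screens the other face, both steer methyl to the face of the oxygen. The product should be the angularly methylated β,γ-unsaturated ketone F2.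
- DBU in CH2Cl2 moves C3=C4 into conjugation, and the route is rejoined at 16.

2. Step 8.
- What may go wrong: C–Si heterolysis at a neopentyl carbon may be sluggish, and the enone may degrade slowly under hot basic fluoride.
- Fallback (oxidative removal of silicon followed by radical deoxygenation): it sets out from 15.
- Tamao–Fleming oxidation (H2O2, KF, KHCO3, THF/MeOH, rt) should give the hydroxymethyl analogue of 16, with CH2OH in place of the C6 methyl group F3.
- Only the primary alcohol reacts with 1,1'-thiocarbonyldiimidazole (DMAP, CH2Cl2), giving the primary imidazolylthiocarbonate F4.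
- Barton–McCombie deoxygenation (Bu3SnH, AIBN, toluene, reflux) returns the route to 16.

3. Step 5.
- What may go wrong: enolisation of the C10 ketone would erode the configuration at C5, and the branched Grignard reagent may reduce the ketone by β-hydride transfer.
- Fallback (an sp2 nucleophile without β-hydrogen, then selective hydrogenation): it sets out from 9.
- Isopropenylmagnesium bromide with CeCl3 in THF at −78 °C should add on the same face and give the isopropenyl methoxytriene carbinol F5.
- The same acidic quench hydrolyses it to the isopropenyl cross-conjugated dienone F6.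
- H2 with RhCl(PPh3)3 in benzene saturates only the 1,1-disubstituted alkene and leaves both trisubstituted enone alkenes, as in the classical selective hydrogenation of carvone. The route is rejoined at 12.

**Further compounds**

F1 | step 7 | (1R,8aR)-1-hydroxy-6-methyl-1-(propan-2-yl)-2,3,6,8a-tetrahydroazulen-5(1H)-one (C2 epimers) | CC1C=C[C@@H]2C(=CC1=O)CC[C@@]2(O)C(C)C
F2 | step 7 | (1R,3aR,8aR)-1-hydroxy-3a,6-dimethyl-1-(propan-2-yl)-2,3,3a,4,6,8a-hexahydroazulen-5(1H)-one (C2 epimers) | CC1C=C[C@@H]2[C@](C)(CC[C@@]2(O)C(C)C)CC1=O
F3 | step 8 | hydroxymethyl analogue of 16 (CH2OH on C6, same spatial arrangement) | CC1=CC[C@@H]2[C@](CO)(CC[C@@]2(O)C(C)C)CC1=O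
F4 | step 8 | O-(C6-methylene) 1H-imidazole-1-carbothioate of F3 | CC1=CC[C@@H]2[C@](COC(=S)n3ccnc3)(CC[C@@]2(O)C(C)C)CC1=O
F5 | step 5 | 5-methoxy-6-methyl-1-(prop-1-en-2-yl)-1,2,3,8a-tetrahydroazulen-1-ol (spatial arrangement as in 11) | COC1=C(C)C=C[C@@H]2C(=C1)CC[C@@]2(O)C(C)=C
F6 | step 5 | 1-hydroxy-6-methyl-1-(prop-1-en-2-yl)-2,3,8,8a-tetrahydroazulen-5(1H)-one (spatial arrangement as in 12) | CC1=CC[C@@H]2C(=CC1=O)CC[C@@]2(O)C(C)=C
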